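(The numbers in the tables were computed on assumed constants; scatter was added.)

| setting | Saturday's | maple | ash |
|---|---|---|---|
| D | 30 mM | 20 mM | 20 mM |
| temperature | 100 °C |  |  |
| remark | run made earlier | at 100 °C until 4.0 h, from then on at 130 °C | at 130 °C throughout |
| time |  | 20 h | 20 h |

Saturday's run (percent of the D charged)

| time / h | J / % | X / % | G / % |
|---|---|---|---|
| 0.250 | 3.0 | 14.5 | 0 |
| 0.833 | 8.6 | 34.4 | 0.2 |
| 1.33 | 11.9 | 43.7 | 1.1 |
| 2.00 | 15.3 | 49.9 | 0.9 |
| 3.00 | 18.2 | 56.6 | 1.2 |
| 4.00 | 21.1 | 59.8 | 2.2 |

(readings scatter by 0.5 percentage points)

- percentages count the D that a species holds: one X counts as two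
- the share counts what is present at the end, not what went on to other products
- the earlier runs do not show what temperature does; that part of a forecast is a guess

- the flask that ends with the higher share of J in all that became J or X or G, or "neither" when 2 percentage points or less lies between them (maple / ash / neither)
- share of J in all that became J or X or G, maple
- share of J in all that became J or X or G, ash

- I started with one easy step: each D that leaves goes to J, or it pairs with a second D into X. G appeared late in Saturday's run, so I booked it with J, as the ring side.
- Closing a ring takes one D, while pairing takes two that meet. So the entries to X against the ring side should shrink as [D] falls. Saturday's cumulative ratio read 4.83 at 0.250 h and 2.57 at 4.00 h.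
- I took the reading at 0.833 h, where the scatter weighs less than at the first. I divided its ratio by the mean fraction of D present up to then, which gave 4.99 at Saturday's charge.
- Dividing by that charge gave my selectivity factor s, the D booked to X per D booked to the ring side, per mM of [D]: 0.166 mM⁻¹.
- With r as s times the charge, I summed the small entries as [D] fell. The ring side came to the logarithm of (one plus r) over (one plus r times the fraction of D left), divided by r.
- As a check, Saturday's run at 4.00 h should hold 23.6% on the ring side, and it read 23.3%.
- For maple, r was 3.32. Closing the books at zero [D], with the heat left out, put 44.0% on the ring side.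
- Saturday's G over J read 0.104 at 4.00 h, which left maple's J share at 39.9%. G was still climbing, so I went below that. Heat is a guess, so I set no number for ash.
- The forecast, higher than my ledger for maple, gave 43% for maple and 46% for ash, so ash: “I favour ash, narrowly”.
- The flasks gave 35.0% for maple and 40.5% for ash, so ash.

    D → J (k = 3.80 × 10⁻⁵ s⁻¹, Ea = 112 kJ mol⁻¹)
    2 D → X (k = 0.00330 M⁻¹ s⁻¹, Ea = 95.0 kJ mol⁻¹)
    J → Q (k = 3.10 × 10⁻⁸ s⁻¹, Ea = 130 kJ mol⁻¹)
    J ⇌ G (K = 0.350, k = 1.10 × 10⁻⁵ s⁻¹, Ea = 125 kJ mol⁻¹, ΔH = −13.0 kJ mol⁻¹)
    (constants at 100 °C)

- Maple closed with D at 0% and X at 55.3%, so 44.7% was not X, beside my 44.0%. Ash stands ahead of maple through the difference in temperature programme: on maple's programme the share in ash goes from 40.5% to 35.0%. In a neighbour of maple charged with 80 mM of D, s gives r of 13.3 and a ring side of 20.0%; that neighbour ended with X at 79.9%, leaving 20.1%.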